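No constant of this flask is printed, so two chemists reason differently from the charges and the dawn run. The steps thought possible are these: E binds X reversibly to D, Q turns D into Z, and Z releases X and G, while Q can also decay to J and E to L.

- dawn: E 0.17 M; Q 0.315 M (fed, over 40 min); X 52 mM; run made earlier
- flask: E 0.35 M; Q 0.315 M (fed, over 40 min); X 52 mM; time 3.0 h

- dawn (time / min: G / %, D / %): 3.00: 1.8, 4.5; 4.00: 2.4, 4.0; 6.00: 3.2, 4.1; 10.0: 8.3, 4.4; 15.0: 13.9, 3.8; 25.0: 31.4, 5.2; 40.0: 56.3, 2.6

(each reading ± 1 percentage point)

- the numbers in the tables scatter with a standard deviation of 1 percentage point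
- steps thought possible: E + X <-> D; Q + D -> Z; Z -> X + G; Q -> J; E -> L

- how much G there is at 3.0 h, in percent of the E charged
- how much D there is at 3.0 h, in percent of the E charged

The first chemist counts. Each G costs one Q, and the flask holds less Q than E, so she calls Q the limiting reagent and expects G at 90.0% of the E charged.

The second chemist looks at rates. At dawn Q entered at 7.87 mM min⁻¹, but between 10.0 min and 40.0 min G grew at 2.72 mM min⁻¹, which is slower. So he sees Q dividing between capture by D and decay to J, and the capture depends on [D].

My own reckoning follows his, and it begins with the binding. D reads 4.5% at 3.00 min and 4.4% at 10.0 min, level within the scatter, so I treat binding as a pre-equilibrium. The first four dawn readings average 7.23 mM of D. Subtract that from the X charged, leaving out Z, which the dawn run does not show. Subtract D and the G at 6.00 min from the E charged. Then the binding constant, [D]/([E][X]), reads 1.03 M⁻¹, with the scatter of its readings.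

Of the catalyst not held as Z, the share standing as D is then K[E]/(1+K[E]). With [E] taken at its charge and Z left out, this gives 13.7 mM of D at the start of the flask, about twice the dawn level.

The forecast takes his side: G 50% (41% to 59%) and D 2.1% (1% to 3%), holding of the dawn run that “Most Q is therefore lost to J”.

The flask gives G 53.7% and D 2.13%, so the split stands against the count of 90.0%.

    E + X ⇌ D (K = 1.10 M⁻¹, k = 1.00 M⁻¹ s⁻¹)
    Q + D → Z (k = 0.100 M⁻¹ s⁻¹)
    Z → X + G (k = 0.0650 s⁻¹)
    Q → J (k = 7.00 × 10⁻⁴ s⁻¹)
    E → L (k = 1.30 × 10⁻⁶ s⁻¹)

At 3.00 h the flask holds 0.127 M of J. With E left at 43%, the binding constant gives D of 2.00%. A neighbour flask stands nearer the count: with 0.088 M of X, G reaches 62.6%, past the forecast's top of 59%. In that neighbour flask, E left at 34% gives D of 2.73% by the same constant, and the flask holds 2.90%.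

The runs stem from a simulated flask for substances that don't exist, and the scatter is random.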